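**Strategy.** Numbering follows the clerodane skeleton (ring A: C5–C10; ring B: C1–C5, C10). Ring A carries oxygen at C6 and C8 and methyl groups on C5 and C9, so it is a masked 5-alkyl-4,6-dimethylresorcinol whose C5 lies para to O8. The route therefore makes the C4–C5 bond by a palladium-catalysed, enantioselective dearomative alkenylation: a flat phenol bearing a (Z)-alkenyl iodide tether on C10 closes ring B, creates quaternary C5 and the C3=C4 alkene, and unveils ring A as a methoxy dienone. Birch reduction, vinylation, Stork–Danheiser transposition and face-selective oxygenation then build C6–C10; a Heck coupling adds the butenolide.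

Key step: step 7

Numbering used below: C17, C18, C19, C20 are the methyl groups on C8, C4, C5, C9; C11=C12 is the side-chain alkene; "top face" is the face of the C19 methyl.

Remark: the sense of induction of the P-chiral ligand in step 7 is not assigned in advance, and whichever ligand enantiomer gives (4aS)-10 is to be used; the configurations drawn for C9 in 11 and C8 in 14 are the expected major ones and are erased in the following steps.

Step 1
Reactants: 1 1-bromo-3,5-dimethoxybenzene
Product: 2 3-bromo-2,4-diiodo-1,5-dimethoxybenzene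
Conditions: NIS (2.2 equiv), CF3CO2H (cat.), MeCN, 0 °C to rt
Reagents that add atoms: N-iodosuccinimide, O=C1CCC(=O)N1I
Why: Electrophilic aromatic iodination; as with other 5-substituted resorcinol dimethyl ethers, both iodines should enter para to a methoxy group (next to bromine) and not between the two methoxy groups.

Step 2
Reactants: 2 3-bromo-2,4-diiodo-1,5-dimethoxybenzene
Product: 3 3-bromo-1,5-dimethoxy-2,4-dimethylbenzene
Conditions: MeZnCl (2.5 equiv), Pd(PPh3)4 (5 mol %), THF, 50 °C
Reagents that add atoms: methylzinc chloride, C[Zn]Cl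
Why: Negishi coupling; oxidative addition should be much faster at the two C–I bonds than at the C–Br bond, which ends up flanked by two ortho methyl groups.

Step 3
Reactants: 3 3-bromo-1,5-dimethoxy-2,4-dimethylbenzene; 4 [2-(1,3-dioxolan-2-yl)ethyl]zinc bromide
Product: 5 2-[2-(3,5-dimethoxy-2,6-dimethylphenyl)ethyl]-1,3-dioxolane
Conditions: 4 (1.5 equiv, THF solution), Pd(OAc)2 (3 mol %), SPhos (6 mol %), THF, 65 °C
Reagents that add atoms: [2-(1,3-dioxolan-2-yl)ethyl]zinc bromide (4), Br[Zn]CCC1OCCO1
Why: Negishi sp2–sp3 coupling, with a bulky electron-rich biarylphosphine chosen for the di-ortho-substituted aryl bromide; it installs C1–C3 with C3 as a masked aldehyde.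

Step 4
Reactants: 5 2-[2-(3,5-dimethoxy-2,6-dimethylphenyl)ethyl]-1,3-dioxolane
Product: 6 3-[2-(1,3-dioxolan-2-yl)ethyl]-5-methoxy-2,4-dimethylphenol
Conditions: NaSEt (3 equiv), DMF, 130 °C; aq. NH4Cl
Reagents that add atoms: none
Why: Thiolate SN2 O-demethylation; the phenoxide formed first should protect the second ether, 5 is symmetric so only one monophenol can form, and the acetal is stable to base.

Step 5
Reactants: 6 3-[2-(1,3-dioxolan-2-yl)ethyl]-5-methoxy-2,4-dimethylphenol
Product: 7 3-(3-hydroxy-5-methoxy-2,6-dimethylphenyl)propanal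
Conditions: 1 M HCl, THF, rt
Reagents that add atoms: water, O
Why: Acid-catalysed acetal hydrolysis; both ring positions next to the side chain are methylated, so the aldehyde cannot cyclise onto the electron-rich arene.

Step 6
Reactants: 7 3-(3-hydroxy-5-methoxy-2,6-dimethylphenyl)propanal; 8 ethyltriphenylphosphonium iodide
Product: 9 3-[(3Z)-4-iodopent-3-en-1-yl]-5-methoxy-2,4-dimethylphenol
Conditions: 8 (2.6 equiv), n-BuLi, THF, 0 °C; I2, −78 °C; NaN(SiMe3)2, −20 °C; then 7, −78 °C to rt; aq. NH4Cl
Reagents that add atoms: ethyltriphenylphosphonium iodide (8), CC[P+](c1ccccc1)(c1ccccc1)c1ccccc1.[I-]; iodine, II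
Why: Stork–Zhao Wittig olefination with the α-iodo ylide made in the flask, which should favour the (Z)-2-iodoalkene (iodine cis to the chain) through the kinetic cis-oxaphosphetane; one equivalent of ylide is spent on the phenol O–H.

Step 7
Reactants: 9 3-[(3Z)-4-iodopent-3-en-1-yl]-5-methoxy-2,4-dimethylphenol
Product: 10 (4aS)-4-methoxy-1,4a,5-trimethyl-7,8-dihydronaphthalen-2(4aH)-one
Conditions: [Pd(cinnamyl)Cl]2 (2.5 mol %), AntPhos (6 mol %, using the enantiomer that gives (4aS)-10), K2CO3 (2 equiv), toluene, 90 °C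
Reagents that add atoms: none
Why: Zerovalent palladium inserts into the C4–I bond, the potassium phenoxide then binds palladium through its para carbon C5 (a seven-membered palladacycle), and C(sp2)–C(sp3) reductive elimination forms C4–C5 with loss of aromaticity, leaving the cross-conjugated methoxy dienone. The closest known reaction type is the palladium-catalysed intramolecular arylative dearomatisation of 4-substituted phenols bearing a tethered aryl bromide (spiro and ring-fused versions, the latter enantioselective with P-chiral monophosphines); here an alkenyl iodide takes the place of the aryl bromide. Ring B (C1–C2–C3–C4–C5–C10) closes as a six-membered ring fused at C5–C10, the tether being anchored on C10 next to the reacting carbon, and the Z geometry of the iodoalkene places C3=C4 inside the ring. The only new stereocentre, quaternary C5, is set by the chiral ligand, which differentiates the two faces of the planar phenoxide in the C–C bond-forming event. The step needs attack through C5 in preference to the other methylated neighbour C9 (ortho to O8) and to O-alkenylation: C5 is the para position of the phenoxide and leads to the more stable para-quinoid dienone, O-attack would need an eight-membered ring, and because both neighbours of C10 carry methyl groups no rearomatising C–H alkenylation can compete.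

Step 8
Reactants: 10 (4aS)-4-methoxy-1,4a,5-trimethyl-7,8-dihydronaphthalen-2(4aH)-one
Product: 11 (1R,4aR,8aR)-4-methoxy-1,4a,5-trimethyl-4a,7,8,8a-tetrahydronaphthalen-2(1H)-one
Conditions: Li (2.5 equiv), t-BuOH (1 equiv), NH3/THF, −78 °C; isoprene, then NH4Cl
Reagents that add atoms: none
Why: Birch-type dissolving-metal enone reduction; the β-carbon C10 should be protonated rather than the methoxy-bearing C6 (the vinylogous ester half is the poorer acceptor), axially and anti to the C19 methyl to give the trans ring fusion, while the isolated C3=C4 alkene is inert and the C9 epimers converge in step 9.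

Step 9
Reactants: 11 (1R,4aR,8aR)-4-methoxy-1,4a,5-trimethyl-4a,7,8,8a-tetrahydronaphthalen-2(1H)-one; 12 vinyl bromide
Product: 13 (1R,4aR,8aS)-1-ethenyl-4-methoxy-1,4a,5-trimethyl-4a,7,8,8a-tetrahydronaphthalen-2(1H)-one
Conditions: LiN(SiMe3)2 (1.3 equiv), 12 (3 equiv, THF solution), Pd2(dba)3 (2.5 mol %), P(t-Bu)3 (6 mol %), toluene, 50 °C
Reagents that add atoms: vinyl bromide (12), C=CBr
Why: Palladium-catalysed ketone enolate α-alkenylation at the only enolisable carbon C9 (C5 is quaternary); the vinyl group should be delivered to the face opposite the axial C19 methyl, placing C11 on the bottom face and C20 axial on the top face.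

Step 10
Reactants: 13 (1R,4aR,8aS)-1-ethenyl-4-methoxy-1,4a,5-trimethyl-4a,7,8,8a-tetrahydronaphthalen-2(1H)-one
Product: 15 (4R,4aR,8aR)-4-ethenyl-3,4,8,8a-tetramethyl-4a,5,6,8a-tetrahydronaphthalen-1(4H)-one, via methyllithium adduct 14 (not isolated)
Conditions: MeLi (1.5 equiv), THF, −78 to 0 °C; then 1 M HCl, rt
Reagents that add atoms: methyllithium, [Li]C; water, O
Why: Stork–Danheiser transposition: 1,2-addition to the vinylogous ester carbonyl C8, then acid ionises the tertiary allylic alcohol to a methoxy-stabilised allyl cation whose hydrolysis gives the C6 ketone with the C7=C8 alkene, so the C8 configuration of 14 does not matter.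

Step 11
Reactants: 15 (4R,4aR,8aR)-4-ethenyl-3,4,8,8a-tetramethyl-4a,5,6,8a-tetrahydronaphthalen-1(4H)-one
Product: 16 (2R,3R,4R,4aR,8aR)-2,3-epoxy-4-ethenyl-3,4,8,8a-tetramethyl-3,4,4a,5,6,8a-hexahydronaphthalen-1(2H)-one
Conditions: 30% H2O2, aq. NaOH, MeOH, 0 °C to rt
Reagents that add atoms: hydrogen peroxide, OO
Why: Weitz–Scheffer nucleophilic epoxidation, which touches only the enone (C3=C4 and the vinyl group are not electrophilic); hydroperoxide should add to C8 axially, anti to the axial C20 methyl, putting the oxirane oxygen on the bottom face at C7 and C8.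

Step 12
Reactants: 16 (2R,3R,4R,4aR,8aR)-2,3-epoxy-4-ethenyl-3,4,8,8a-tetramethyl-3,4,4a,5,6,8a-hexahydronaphthalen-1(2H)-one
Product: 17 (3S,4R,4aR,8aR)-4-ethenyl-3-hydroxy-3,4,8,8a-tetramethyl-3,4,4a,5,6,8a-hexahydronaphthalen-1(2H)-one
Conditions: SmI2 (2.2 equiv), THF/MeOH, −90 °C
Reagents that add atoms: none
Why: Single-electron reductive cleavage of the α C–O bond of an α,β-epoxy ketone; the C8–O bond is untouched, so the axial tertiary alcohol keeps its configuration, and methanol protonates the samarium enolate before β-elimination.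

Step 13
Reactants: 17 (3S,4R,4aR,8aR)-4-ethenyl-3-hydroxy-3,4,8,8a-tetramethyl-3,4,4a,5,6,8a-hexahydronaphthalen-1(2H)-one
Product: 18 (2R,3R,4R,4aR,8aR)-4-ethenyl-2,3-dihydroxy-3,4,8,8a-tetramethyl-3,4,4a,5,6,8a-hexahydronaphthalen-1(2H)-one
Conditions: LiN(i-Pr)2 (2.3 equiv), THF, −78 °C (17 added to the base); (camphorsulfonyl)oxaziridine (1.3 equiv), −78 °C; aq. NH4Cl
Reagents that add atoms: (camphorsulfonyl)oxaziridine (either enantiomer), CC1(C)C2CCC13CS(=O)(=O)N4OC34C2
Why: Davis oxidation of the alkoxide–enolate dianion (C7 is the only enolisable carbon); the top face of C7 is blocked by the syn-axial C19 and C20 methyls, so oxygen should enter from the bottom face to give the equatorial 7-OH cis to 8-OH.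

Step 14
Reactants: 18 (2R,3R,4R,4aR,8aR)-4-ethenyl-2,3-dihydroxy-3,4,8,8a-tetramethyl-3,4,4a,5,6,8a-hexahydronaphthalen-1(2H)-one
Product: 19 (2R,3R,4R,4aR,8aR)-4-ethenyl-3-hydroxy-3,4,8,8a-tetramethyl-1-oxo-1,2,3,4,4a,5,6,8a-octahydronaphthalen-2-yl 2-methylpropanoate
Conditions: i-PrCOCl (1.2 equiv), pyridine, DMAP (cat.), CH2Cl2, 0 °C
Reagents that add atoms: isobutyryl chloride, CC(C)C(Cl)=O
Why: DMAP-catalysed O-acylation of the only secondary alcohol; the axial tertiary 8-OH is too hindered, and acylating while C6 is still a ketone distinguishes O7 from O6.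

Step 15
Reactants: 19 (2R,3R,4R,4aR,8aR)-4-ethenyl-3-hydroxy-3,4,8,8a-tetramethyl-1-oxo-1,2,3,4,4a,5,6,8a-octahydronaphthalen-2-yl 2-methylpropanoate
Product: 20 (1R,2S,3R,4R,4aS,8aR)-4-ethenyl-1,3-dihydroxy-3,4,8,8a-tetramethyl-1,2,3,4,4a,5,6,8a-octahydronaphthalen-2-yl 2-methylpropanoate
Conditions: Me4NBH(OAc)3, MeCN/AcOH, −20 °C
Reagents that add atoms: none
Why: Evans–Saksena hydroxyl-directed reduction; the borohydride bound to the axial 8-OH should deliver hydride to the bottom face of C6, giving the equatorial 6-OH anti to 8-OH, and the weakly acidic medium disfavours acyl migration.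

Step 16
Reactants: 20 (1R,2S,3R,4R,4aS,8aR)-4-ethenyl-1,3-dihydroxy-3,4,8,8a-tetramethyl-1,2,3,4,4a,5,6,8a-octahydronaphthalen-2-yl 2-methylpropanoate
Product: 21 (1R,2S,3R,4R,4aS,8aR)-1-acetoxy-4-ethenyl-3-hydroxy-3,4,8,8a-tetramethyl-1,2,3,4,4a,5,6,8a-octahydronaphthalen-2-yl 2-methylpropanoate
Conditions: Ac2O, pyridine, DMAP (cat.), rt
Reagents that add atoms: acetic anhydride, CC(=O)OC(C)=O
Why: DMAP-catalysed acetylation of the secondary equatorial 6-OH; the tertiary axial 8-OH should stay free under these mild conditions.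

Step 17
Reactants: 21 (1R,2S,3R,4R,4aS,8aR)-1-acetoxy-4-ethenyl-3-hydroxy-3,4,8,8a-tetramethyl-1,2,3,4,4a,5,6,8a-octahydronaphthalen-2-yl 2-methylpropanoate; 22 4-bromofuran-2(5H)-one
Product: 23 CNP0207114.1, (1R,2S,3R,4R,4aS,8aR)-1-acetoxy-3-hydroxy-3,4,8,8a-tetramethyl-4-[(E)-2-(5-oxo-2,5-dihydrofuran-3-yl)ethenyl]-1,2,3,4,4a,5,6,8a-octahydronaphthalen-2-yl 2-methylpropanoate
Conditions: 22 (1.5 equiv), Pd(OAc)2 (10 mol %), Bu4NCl, NaHCO3, DMF, 70 °C
Reagents that add atoms: 4-bromofuran-2(5H)-one (22), O=C1C=C(Br)CO1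
Why: Heck coupling under ligand-free phase-transfer conditions; the alkenylpalladium species adds to the terminal carbon of the only monosubstituted alkene, and syn β-hydride elimination can only give the (E)-C11=C12 diene because C9 is quaternary, while the trisubstituted C3=C4 alkene is inert.

**Compound list**

1 | 1-bromo-3,5-dimethoxybenzene | COc1cc(Br)cc(OC)c1 | starting material
2 | 3-bromo-2,4-diiodo-1,5-dimethoxybenzene | COc1cc(OC)c(I)c(Br)c1I | intermediate
3 | 3-bromo-1,5-dimethoxy-2,4-dimethylbenzene | COc1cc(OC)c(C)c(Br)c1C | intermediate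
4 | [2-(1,3-dioxolan-2-yl)ethyl]zinc bromide | Br[Zn]CCC1OCCO1 | starting material
5 | 2-[2-(3,5-dimethoxy-2,6-dimethylphenyl)ethyl]-1,3-dioxolane | COc1cc(OC)c(C)c(CCC2OCCO2)c1C | intermediate
6 | 3-[2-(1,3-dioxolan-2-yl)ethyl]-5-methoxy-2,4-dimethylphenol | COc1cc(O)c(C)c(CCC2OCCO2)c1C | intermediate
7 | 3-(3-hydroxy-5-methoxy-2,6-dimethylphenyl)propanal | COc1cc(O)c(C)c(CCC=O)c1C | intermediate
8 | ethyltriphenylphosphonium iodide | CC[P+](c1ccccc1)(c1ccccc1)c1ccccc1.[I-] | starting material
9 | 3-[(3Z)-4-iodopent-3-en-1-yl]-5-methoxy-2,4-dimethylphenol | COc1cc(O)c(C)c(CC/C=C(/C)I)c1C | intermediate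
10 | (4aS)-4-methoxy-1,4a,5-trimethyl-7,8-dihydronaphthalen-2(4aH)-one | COC1=CC(=O)C(C)=C2CCC=C(C)[C@]12C | intermediate
11 | (1R,4aR,8aR)-4-methoxy-1,4a,5-trimethyl-4a,7,8,8a-tetrahydronaphthalen-2(1H)-one | COC1=CC(=O)[C@H](C)[C@H]2CCC=C(C)[C@]12C | intermediate
12 | vinyl bromide (bromoethene) | C=CBr | starting material
13 | (1R,4aR,8aS)-1-ethenyl-4-methoxy-1,4a,5-trimethyl-4a,7,8,8a-tetrahydronaphthalen-2(1H)-one | COC1=CC(=O)[C@](C)(C=C)[C@H]2CCC=C(C)[C@]12C | intermediate
14 | (1R,2R,4aR,8aR)-1-ethenyl-4-methoxy-1,2,4a,5-tetramethyl-1,2,4a,7,8,8a-hexahydronaphthalen-2-ol | COC1=C[C@@](C)(O)[C@](C)(C=C)[C@H]2CCC=C(C)[C@]12C | intermediate (not isolated)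
15 | (4R,4aR,8aR)-4-ethenyl-3,4,8,8a-tetramethyl-4a,5,6,8a-tetrahydronaphthalen-1(4H)-one | O=C1C=C(C)[C@](C)(C=C)[C@H]2CCC=C(C)[C@]12C | intermediate
16 | (2R,3R,4R,4aR,8aR)-2,3-epoxy-4-ethenyl-3,4,8,8a-tetramethyl-3,4,4a,5,6,8a-hexahydronaphthalen-1(2H)-one | O=C1[C@@H]2O[C@]2(C)[C@](C)(C=C)[C@H]3CCC=C(C)[C@]13C | intermediate
17 | (3S,4R,4aR,8aR)-4-ethenyl-3-hydroxy-3,4,8,8a-tetramethyl-3,4,4a,5,6,8a-hexahydronaphthalen-1(2H)-one | O=C1C[C@](C)(O)[C@](C)(C=C)[C@H]2CCC=C(C)[C@]12C | intermediate
18 | (2R,3R,4R,4aR,8aR)-4-ethenyl-2,3-dihydroxy-3,4,8,8a-tetramethyl-3,4,4a,5,6,8a-hexahydronaphthalen-1(2H)-one | O=C1[C@H](O)[C@](C)(O)[C@](C)(C=C)[C@H]2CCC=C(C)[C@]12C | intermediate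
19 | (2R,3R,4R,4aR,8aR)-4-ethenyl-3-hydroxy-3,4,8,8a-tetramethyl-1-oxo-1,2,3,4,4a,5,6,8a-octahydronaphthalen-2-yl 2-methylpropanoate | O=C1[C@H](OC(=O)C(C)C)[C@](C)(O)[C@](C)(C=C)[C@H]2CCC=C(C)[C@]12C | intermediate
20 | (1R,2S,3R,4R,4aS,8aR)-4-ethenyl-1,3-dihydroxy-3,4,8,8a-tetramethyl-1,2,3,4,4a,5,6,8a-octahydronaphthalen-2-yl 2-methylpropanoate | O[C@H]1[C@H](OC(=O)C(C)C)[C@](C)(O)[C@](C)(C=C)[C@H]2CCC=C(C)[C@]12C | intermediate
21 | (1R,2S,3R,4R,4aS,8aR)-1-acetoxy-4-ethenyl-3-hydroxy-3,4,8,8a-tetramethyl-1,2,3,4,4a,5,6,8a-octahydronaphthalen-2-yl 2-methylpropanoate | CC(=O)O[C@H]1[C@H](OC(=O)C(C)C)[C@](C)(O)[C@](C)(C=C)[C@H]2CCC=C(C)[C@]12C | intermediate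
22 | 4-bromofuran-2(5H)-one | O=C1C=C(Br)CO1 | starting material
23 | CNP0207114.1, (1R,2S,3R,4R,4aS,8aR)-1-acetoxy-3-hydroxy-3,4,8,8a-tetramethyl-4-[(E)-2-(5-oxo-2,5-dihydrofuran-3-yl)ethenyl]-1,2,3,4,4a,5,6,8a-octahydronaphthalen-2-yl 2-methylpropanoate | CC(=O)O[C@H]1[C@H](OC(=O)C(C)C)[C@](C)(O)[C@](C)(/C=C/C2=CC(=O)OC2)[C@H]2CCC=C(C)[C@]12C | target

**Step count and risks**

Total step count: 17. Longest linear sequence: 17 steps (from 1; compounds 4, 8, 12 and 22 are commercial).

Steps most likely to fail: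

Step 7. The C–C reductive elimination may take place at the ortho carbon C9 instead of C5, or the ligand may discriminate the two faces of the phenoxide poorly, so that the dienone forms as the wrong constitutional isomer or with low enantiomeric purity. The fallback activates an alkyne as the electrophile instead of cross-coupling an alkenyl halide; it sets out from 3 and comes back at 10. 5-Bromopent-2-yne is converted with Zn dust (LiCl, THF) into pent-3-yn-1-ylzinc bromide F1, which is coupled with 3 (Pd(OAc)2, SPhos, THF) to give 1,5-dimethoxy-2,4-dimethyl-3-(pent-3-yn-1-yl)benzene F2. Mono-demethylation with NaSEt in DMF gives 5-methoxy-2,4-dimethyl-3-(pent-3-yn-1-yl)phenol F3. A cationic gold catalyst (Ph3PAuNTf2, CH2Cl2, rt) should then promote attack of C5 on C4 in a 6-endo-dig dearomative carbocyclisation, and protodeauration should give racemic 4-methoxy-1,4a,5-trimethyl-7,8-dihydronaphthalen-2(4aH)-one F4. Compound 10 would be separated from F4 by preparative chromatography on a chiral stationary phase.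

Step 9. The crowded, fully substituted palladium enolate may undergo C–C reductive elimination too slowly, so that dehydrohalogenation of vinyl bromide or O-alkenylation takes over and the quaternary centre is not formed. The fallback replaces cross-coupling by conjugate addition and thermal elimination; it sets out from 11 and comes back at 13. The lithium enolate of 11 (LiN(i-Pr)2, THF, −78 °C) is added in a Michael reaction to phenyl vinyl sulfoxide, from the face opposite the C19 methyl, to give (1R,4aR,8aS)-4-methoxy-1,4a,5-trimethyl-1-[2-(phenylsulfinyl)ethyl]-4a,7,8,8a-tetrahydronaphthalen-2(1H)-one F5 (both configurations at sulfur). Thermal syn-elimination (toluene, 110 °C, CaCO3) should then give 13.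

Step 13. The tertiary lithium aldolate may open ring A by retro-aldol cleavage before C-enolisation is complete, or the oxidant may approach C7 from the top face. The fallback avoids the strongly basic dianion by oxidising a neutral silyl enol ether; it sets out from 17 and comes back at 18. Soft enolisation with Me3SiOTf/Et3N (CH2Cl2, 0 °C) silylates both the ketone and the tertiary alcohol to give (3S,4R,4aR,8aR)-4-ethenyl-3,4,8,8a-tetramethyl-1,3-bis(trimethylsilyloxy)-3,4,4a,5,6,8a-hexahydronaphthalene F6. Rubottom oxidation with dimethyldioxirane (acetone, −78 °C, where the isolated alkenes should not react), followed by citric acid in MeOH, should give 18.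

**Further compounds**

F1 | step 7 | pent-3-yn-1-ylzinc bromide | CC#CCC[Zn]Br
F2 | step 7 | 1,5-dimethoxy-2,4-dimethyl-3-(pent-3-yn-1-yl)benzene | COc1cc(OC)c(C)c(CCC#CC)c1C
F3 | step 7 | 5-methoxy-2,4-dimethyl-3-(pent-3-yn-1-yl)phenol | COc1cc(O)c(C)c(CCC#CC)c1C
F4 | step 7 | racemic 4-methoxy-1,4a,5-trimethyl-7,8-dihydronaphthalen-2(4aH)-one | COC1=CC(=O)C(C)=C2CCC=C(C)C12C
F5 | step 9 | (1R,4aR,8aS)-4-methoxy-1,4a,5-trimethyl-1-[2-(phenylsulfinyl)ethyl]-4a,7,8,8a-tetrahydronaphthalen-2(1H)-one | COC1=CC(=O)[C@](C)(CCS(=O)c3ccccc3)[C@H]2CCC=C(C)[C@]12C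
F6 | step 13 | (3S,4R,4aR,8aR)-4-ethenyl-3,4,8,8a-tetramethyl-1,3-bis(trimethylsilyloxy)-3,4,4a,5,6,8a-hexahydronaphthalene | C[Si](C)(C)OC1=C[C@](C)(O[Si](C)(C)C)[C@](C)(C=C)[C@H]2CCC=C(C)[C@]12C
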